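**Strategy.** Neovibsanin I is disconnected at the C6–C7 bond of its cyclohexene ring (hexahydroisobenzofuran numbering: C6 is the quaternary carbon bearing methyl and 4-methylpent-3-enyl, C7 the ring CH bearing the enol ester arm). C4, C5, C6, the methyl group and the prenylated chain are the ten carbons of (R)-citronellal, whose tertiary C–H stereocentre is turned into the quaternary centre with retention when a rhodium vinylcarbenoid at C7 inserts into it (1,6-insertion), closing the carbocycle and setting C7. The precursor is an α-diazo ester on C3 of a 4-(1-silyloxycitronellyl)butenolide; its lactone later becomes the acetonyl dihydrofuran, its ester the enol ester.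

Key step: step 4

Remark: 3,4-dibromofuran-2(5H)-one (also the NaBH4 reduction product of mucobromic acid) and (R)-citronellal of high enantiomeric purity are taken as commercial; atom labels C1–C7a follow the hexahydroisobenzofuran numbering of the target (C1 carries the 2-oxopropyl group, C3 is the OCH2, C4 the carbinol).

Step 1
Reactants: 1 3,4-dibromofuran-2(5H)-one; 2 (R)-citronellal
Product: 4 3-bromo-4-[(1R,3R)-1-hydroxy-3,7-dimethyloct-6-en-1-yl]furan-2(5H)-one, via alkenylchromium dichloride 3 (not isolated)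
Conditions: CrCl2 (3 equiv), NiCl2 (cat.), chiral oxazoline–sulfonamide ligand (stoichiometric; the enantiomer that delivers the 1R carbinol), Et3N, THF, rt
Reagents that add atoms: none
Why: Nozaki–Hiyama–Kishi coupling: zerovalent nickel inserts into the more activated C4–Br bond (a vinylogous acyl bromide) rather than C3–Br, transmetalation to trivalent chromium gives 3, which adds chemoselectively to the aldehyde, and the new carbinol centre (1R) is set by the chiral ligand on chromium (reagent control) while the citronellal centre is untouched.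

Step 2
Reactants: 4 3-bromo-4-[(1R,3R)-1-hydroxy-3,7-dimethyloct-6-en-1-yl]furan-2(5H)-one
Product: 5 3-bromo-4-[(1R,3R)-1-(tert-butyldimethylsilyloxy)-3,7-dimethyloct-6-en-1-yl]furan-2(5H)-one
Conditions: TBSOTf, 2,6-lutidine, CH2Cl2, −78 °C
Reagents that add atoms: tert-butyldimethylsilyl trifluoromethanesulfonate (TBSOTf), CC(C)(C)[Si](C)(C)OS(=O)(=O)C(F)(F)F
Why: Standard silylation of a secondary alcohol with a non-nucleophilic base; the silyl ether blocks O–H insertion in step 4 and should survive every later step until the end.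

Step 3
Reactants: 5 3-bromo-4-[(1R,3R)-1-(tert-butyldimethylsilyloxy)-3,7-dimethyloct-6-en-1-yl]furan-2(5H)-one; 6 ethyl diazoacetate
Product: 7 ethyl 2-diazo-2-{4-[(1R,3R)-1-(tert-butyldimethylsilyloxy)-3,7-dimethyloct-6-en-1-yl]-2-oxo-2,5-dihydrofuran-3-yl}acetate
Conditions: Pd(PPh3)4 (5 mol %), Ag2CO3 (0.5 equiv), Et3N, PhMe, rt, dark
Reagents that add atoms: none
Why: Palladium-catalysed cross-coupling of a vinyl halide with the C–H bond of a diazo ester (oxidative addition, silver-assisted transfer of the diazoacetate carbon, reductive elimination) keeps the diazo group and is known for aryl and vinyl iodides; the α-bromo enoate is an activated halide, and no stereocentre is formed.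

Step 4
Reactants: 7 ethyl 2-diazo-2-{4-[(1R,3R)-1-(tert-butyldimethylsilyloxy)-3,7-dimethyloct-6-en-1-yl]-2-oxo-2,5-dihydrofuran-3-yl}acetate
Product: 9 ethyl (4R,6S,7R)-4-(tert-butyldimethylsilyloxy)-6-methyl-6-(4-methylpent-3-en-1-yl)-1-oxo-1,3,4,5,6,7-hexahydroisobenzofuran-7-carboxylate, via rhodium vinylcarbenoid 8 (not isolated)
Conditions: Rh2(esp)2 (1 mol %; esp = α,α,α′,α′-tetramethyl-1,3-benzenedipropionate), CH2Cl2, slow addition of 7, rt
Reagents that add atoms: none
Why: Loss of N2 from 7 gives the electrophilic rhodium vinylcarbenoid 8, whose carbene carbon (future C7) engages the tertiary C–H bond of the citronellal stereocentre (future C6) in a concerted, three-centre, hydride-transfer-like insertion. The closest known reaction type is the intramolecular carbenoid C–H insertion of diazo esters into stereogenic tertiary C–H bonds, which is established to proceed with retention of configuration. The cyclohexene ring is closed in the 1,6-insertion mode, giving a six-membered carbocycle that contains the butenolide C=C. C6 is controlled by the (R)-centre of citronellal (retention), so methyl and 4-methylpent-3-enyl cannot change places. C7 should be set by a half-chair transition state in which the silyloxy group and the long chain are pseudo-equatorial, the bulky dirhodium unit takes the open pseudo-axial site and the ester ends pseudo-equatorial, trans to the chain. The step needs 1,6- over the usually faster 1,5-insertion, and the substrate secures this because the 1,5-path would attack a CH2 deactivated by the β-silyloxy group and would build a strained bicyclo[3.3.0]oct-1(5)-ene on the butenolide double bond, while the target C–H is tertiary and the most hydridic; no ketone or free OH is present to divert the carbenoid into ylide or O–H insertion paths.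

Step 5
Reactants: 9 ethyl (4R,6S,7R)-4-(tert-butyldimethylsilyloxy)-6-methyl-6-(4-methylpent-3-en-1-yl)-1-oxo-1,3,4,5,6,7-hexahydroisobenzofuran-7-carboxylate
Product: 10 ethyl (4R,6S,7R)-4-(tert-butyldimethylsilyloxy)-1-hydroxy-6-methyl-6-(4-methylpent-3-en-1-yl)-1,3,4,5,6,7-hexahydroisobenzofuran-7-carboxylate (lactol, both C1 epimers)
Conditions: DIBAL-H (1.1 equiv), CH2Cl2, −78 °C; aqueous Rochelle salt
Reagents that add atoms: none
Why: DIBAL-H should stop at the aluminium hemiacetal of the lactone at −78 °C (lactone-to-lactol reduction), while the ethyl ester flanked by a quaternary carbon is far more hindered; the neutral work-up avoids dehydration of the lactol to a furan, and the anomeric centre is inconsequential.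

Step 6
Reactants: 10 lactol; 11 1-(triphenylphosphoranylidene)propan-2-one
Product: 13 ethyl (1S,4R,6S,7R)-4-(tert-butyldimethylsilyloxy)-6-methyl-6-(4-methylpent-3-en-1-yl)-1-(2-oxopropyl)-1,3,4,5,6,7-hexahydroisobenzofuran-7-carboxylate, via dienone alcohol 12 (not isolated)
Conditions: PhMe, 80 °C; then DBU (cat.), 0 °C
Reagents that add atoms: none
Why: The lactol reacts through its open (Z)-hydroxy-enal form in a Wittig olefination with the stabilised ylide (E-enone 12), and the liberated allylic alcohol closes the dihydrofuran by a reversible 5-exo-trig oxa-Michael addition; C1 is set under thermodynamic control, the 2-oxopropyl group being expected to settle anti to the C7 ester across the flat tetrasubstituted alkene.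

Step 7
Reactants: 13 keto ester
Product: 14 1-[(1S,4R,6S,7R)-4-(tert-butyldimethylsilyloxy)-7-(hydroxymethyl)-6-methyl-6-(4-methylpent-3-en-1-yl)-1,3,4,5,6,7-hexahydroisobenzofuran-1-yl]propan-2-ol (carbinol epimers)
Conditions: LiAlH4, THF, 0 °C; Na2SO4·10H2O
Reagents that add atoms: none
Why: LiAlH4 reduces the hindered ethyl ester to the primary alcohol and unavoidably the ketone to a secondary alcohol (epimers of no consequence), leaving silyl ether, allylic ether and alkenes untouched.

Step 8
Reactants: 14 diol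
Product: 15 (1S,4R,6S,7R)-4-(tert-butyldimethylsilyloxy)-6-methyl-6-(4-methylpent-3-en-1-yl)-1-(2-oxopropyl)-1,3,4,5,6,7-hexahydroisobenzofuran-7-carbaldehyde
Conditions: Dess–Martin periodinane (2.4 equiv), CH2Cl2, 0 °C to rt
Reagents that add atoms: none
Why: Dess–Martin oxidation returns the ketone and gives the aldehyde under non-basic conditions that should not epimerise the α-stereocentre C7 or open the ring by retro-oxa-Michael reaction.

Step 9
Reactants: 16 3-methylbut-2-enoic acid; 17 chloromethyl chlorosulfate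
Product: 18 chloromethyl 3-methylbut-2-enoate
Conditions: NaHCO3, Bu4NHSO4 (cat.), CH2Cl2/H2O, rt
Reagents that add atoms: none
Why: Phase-transfer O-alkylation of the carboxylate with chloromethyl chlorosulfate (chlorosulfate as leaving group) is the standard route to chloromethyl esters.

Step 10
Reactants: 18 chloromethyl 3-methylbut-2-enoate
Product: 19 [(3-methylbut-2-enoyloxy)methyl]triphenylphosphonium chloride
Conditions: PPh3, PhMe, 80 °C
Reagents that add atoms: triphenylphosphine, c1ccc(cc1)P(c1ccccc1)c1ccccc1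
Why: SN2 quaternisation of triphenylphosphine by the activated α-acyloxy chloride gives the (acyloxymethyl)phosphonium salt.

Step 11
Reactants: 15 keto aldehyde; 19 [(3-methylbut-2-enoyloxy)methyl]triphenylphosphonium chloride
Product: 21 (E)-2-[(1S,4R,6S,7R)-4-(tert-butyldimethylsilyloxy)-6-methyl-6-(4-methylpent-3-en-1-yl)-1-(2-oxopropyl)-1,3,4,5,6,7-hexahydroisobenzofuran-7-yl]ethenyl 3-methylbut-2-enoate, via acyloxymethylene ylide 20 (not isolated)
Conditions: 19, NaHMDS, THF, −78 °C; then 15, −78 to 0 °C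
Reagents that add atoms: none
Why: Wittig olefination with an acyloxymethylene phosphorane turns the aldehyde directly into the enol ester; the aldehyde is far more electrophilic than the methyl ketone, the low temperature limits epimerisation at C7, and the E isomer (the target geometry) is to be separated from the E/Z mixture that such ylides can give.

Step 12
Reactants: 21 silyl ether of the target
Product: 22 neovibsanin I
Conditions: HF·pyridine, pyridine, THF, 0 °C to rt
Reagents that add atoms: none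
Why: Buffered HF·pyridine cleaves the secondary silyl ether without the basic conditions (retro-oxa-Michael reaction, acyl transfer) that fluoride salts would bring, leaving enol ester and ketone intact.

**Compound list**

1 | 3,4-dibromofuran-2(5H)-one | O=C1OCC(Br)=C1Br | starting material
2 | (R)-citronellal, (3R)-3,7-dimethyloct-6-enal | O=CC[C@H](C)CCC=C(C)C | starting material
3 | (3-bromo-2-oxo-2,5-dihydrofuran-4-yl)chromium dichloride (trivalent chromium, chiral ligand omitted; not isolated) | O=C1OCC([Cr](Cl)Cl)=C1Br | intermediate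
4 | 3-bromo-4-[(1R,3R)-1-hydroxy-3,7-dimethyloct-6-en-1-yl]furan-2(5H)-one | O=C1OCC(=C1Br)[C@H](O)C[C@H](C)CCC=C(C)C | intermediate
5 | 3-bromo-4-[(1R,3R)-1-(tert-butyldimethylsilyloxy)-3,7-dimethyloct-6-en-1-yl]furan-2(5H)-one | O=C1OCC(=C1Br)[C@H](O[Si](C)(C)C(C)(C)C)C[C@H](C)CCC=C(C)C | intermediate
6 | ethyl diazoacetate | CCOC(=O)C=[N+]=[N-] | starting material
7 | ethyl 2-diazo-2-{4-[(1R,3R)-1-(tert-butyldimethylsilyloxy)-3,7-dimethyloct-6-en-1-yl]-2-oxo-2,5-dihydrofuran-3-yl}acetate | O=C1OCC(=C1C(=[N+]=[N-])C(=O)OCC)[C@H](O[Si](C)(C)C(C)(C)C)C[C@H](C)CCC=C(C)C | intermediate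
8 | rhodium vinylcarbenoid from 7 (one Rh of the Rh2(esp)2 unit shown, ligands omitted; not isolated) | O=C1OCC(=C1C(=[Rh])C(=O)OCC)[C@H](O[Si](C)(C)C(C)(C)C)C[C@H](C)CCC=C(C)C | intermediate
9 | ethyl (4R,6S,7R)-4-(tert-butyldimethylsilyloxy)-6-methyl-6-(4-methylpent-3-en-1-yl)-1-oxo-1,3,4,5,6,7-hexahydroisobenzofuran-7-carboxylate | O=C1OCC2=C1[C@H](C(=O)OCC)[C@@](C)(CCC=C(C)C)C[C@H]2O[Si](C)(C)C(C)(C)C | intermediate
10 | ethyl (4R,6S,7R)-4-(tert-butyldimethylsilyloxy)-1-hydroxy-6-methyl-6-(4-methylpent-3-en-1-yl)-1,3,4,5,6,7-hexahydroisobenzofuran-7-carboxylate (C1 epimers) | OC1OCC2=C1[C@H](C(=O)OCC)[C@@](C)(CCC=C(C)C)C[C@H]2O[Si](C)(C)C(C)(C)C | intermediate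
11 | 1-(triphenylphosphoranylidene)propan-2-one | CC(=O)C=P(c1ccccc1)(c1ccccc1)c1ccccc1 | starting material
12 | ethyl (1R,4R,6S)-4-(tert-butyldimethylsilyloxy)-3-(hydroxymethyl)-6-methyl-6-(4-methylpent-3-en-1-yl)-2-[(E)-3-oxobut-1-en-1-yl]cyclohex-2-ene-1-carboxylate (not isolated) | OCC1=C(/C=C/C(C)=O)[C@H](C(=O)OCC)[C@@](C)(CCC=C(C)C)C[C@H]1O[Si](C)(C)C(C)(C)C | intermediate
13 | ethyl (1S,4R,6S,7R)-4-(tert-butyldimethylsilyloxy)-6-methyl-6-(4-methylpent-3-en-1-yl)-1-(2-oxopropyl)-1,3,4,5,6,7-hexahydroisobenzofuran-7-carboxylate | CC(=O)C[C@@H]1OCC2=C1[C@H](C(=O)OCC)[C@@](C)(CCC=C(C)C)C[C@H]2O[Si](C)(C)C(C)(C)C | intermediate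
14 | 1-[(1S,4R,6S,7R)-4-(tert-butyldimethylsilyloxy)-7-(hydroxymethyl)-6-methyl-6-(4-methylpent-3-en-1-yl)-1,3,4,5,6,7-hexahydroisobenzofuran-1-yl]propan-2-ol (carbinol epimers) | CC(O)C[C@@H]1OCC2=C1[C@H](CO)[C@@](C)(CCC=C(C)C)C[C@H]2O[Si](C)(C)C(C)(C)C | intermediate
15 | (1S,4R,6S,7R)-4-(tert-butyldimethylsilyloxy)-6-methyl-6-(4-methylpent-3-en-1-yl)-1-(2-oxopropyl)-1,3,4,5,6,7-hexahydroisobenzofuran-7-carbaldehyde | CC(=O)C[C@@H]1OCC2=C1[C@H](C=O)[C@@](C)(CCC=C(C)C)C[C@H]2O[Si](C)(C)C(C)(C)C | intermediate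
16 | 3-methylbut-2-enoic acid | CC(C)=CC(=O)O | starting material
17 | chloromethyl chlorosulfate | ClCOS(=O)(=O)Cl | starting material
18 | chloromethyl 3-methylbut-2-enoate | CC(C)=CC(=O)OCCl | intermediate
19 | [(3-methylbut-2-enoyloxy)methyl]triphenylphosphonium chloride | CC(C)=CC(=O)OC[P+](c1ccccc1)(c1ccccc1)c1ccccc1.[Cl-] | intermediate
20 | (triphenylphosphoranylidene)methyl 3-methylbut-2-enoate (ylide; not isolated) | CC(C)=CC(=O)OC=P(c1ccccc1)(c1ccccc1)c1ccccc1 | intermediate
21 | (E)-2-[(1S,4R,6S,7R)-4-(tert-butyldimethylsilyloxy)-6-methyl-6-(4-methylpent-3-en-1-yl)-1-(2-oxopropyl)-1,3,4,5,6,7-hexahydroisobenzofuran-7-yl]ethenyl 3-methylbut-2-enoate | CC(=O)C[C@@H]1OCC2=C1[C@H](/C=C/OC(=O)C=C(C)C)[C@@](C)(CCC=C(C)C)C[C@H]2O[Si](C)(C)C(C)(C)C | intermediate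
22 | neovibsanin I, (E)-2-[(1S,4R,6S,7R)-4-hydroxy-6-methyl-6-(4-methylpent-3-en-1-yl)-1-(2-oxopropyl)-1,3,4,5,6,7-hexahydroisobenzofuran-7-yl]ethenyl 3-methylbut-2-enoate | CC(=O)C[C@@H]1OCC2=C1[C@H](/C=C/OC(=O)C=C(C)C)[C@@](C)(CCC=C(C)C)C[C@H]2O | target

**Total step count:** 12. **Longest linear sequence:** 10 (steps 1–8, 11, 12; steps 9–10 make the phosphonium salt).

**Steps most likely to fail**

1. Step 4 (key step). The carbenoid may insert into the C5 methylene instead (five-ring closure), dimerise, or close with poor facial control at C7. Fallback, setting out from 5 and returning at 9: the diazo ester is replaced by a 1-sulfonyl-1,2,3-triazole as carbene source, a class documented to favour tertiary C–H bonds. Stille coupling of 5 with ethynyltributylstannane (Pd(PPh3)4, PhMe, 60 °C) gives 3-ethynyl-4-[(1R,3R)-1-(tert-butyldimethylsilyloxy)-3,7-dimethyloct-6-en-1-yl]furan-2(5H)-one F1. Cycloaddition with tosyl azide catalysed by copper thiophene-2-carboxylate (CuTC, PhMe, rt) gives the 1-tosyltriazol-4-yl butenolide F2. Rh2(S-NTTL)4 in CHCl3 at 70 °C releases N2 and the α-imino carbene inserts into the same tertiary C–H bond to give the bicyclic N-tosyl imine F3, which is hydrolysed on wet basic alumina to the bicyclic lactone aldehyde F4. Pinnick oxidation (NaClO2, NaH2PO4, 2-methylbut-2-ene) gives the bicyclic lactone acid F5, and EtI/K2CO3 in DMF returns 9.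

2. Step 3. Oxidative addition of the vinyl bromide may be slow, so that palladium decomposes the diazo ester instead, or the product may cyclise to a 3H-pyrazole on standing. Fallback, setting out from 5 and returning at 7: Negishi coupling of 5 with the Reformatsky reagent BrZnCH2CO2Et (Pd2(dba)3, XPhos, THF, 50 °C) gives ethyl 2-{4-[(1R,3R)-1-(tert-butyldimethylsilyloxy)-3,7-dimethyloct-6-en-1-yl]-2-oxo-2,5-dihydrofuran-3-yl}acetate F6. Diazo transfer (4-acetamidobenzenesulfonyl azide, DBU, MeCN, 0 °C) then gives 7, which is used at once.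

3. Step 11. The ylide may give poor E/Z selectivity, be consumed by enolisation of the methyl ketone, or epimerise C7. Fallback, setting out from 15 and returning at 21: Takai-type olefination of 15 with Cl2CHB(pin), CrCl2 and LiI in THF is aldehyde-selective and E-selective and gives the (E)-alkenyl pinacol boronate F7. KHF2 in aqueous MeOH gives the potassium (E)-alkenyltrifluoroborate F8. Copper-catalysed oxidative coupling with acid 16 (CuBr cat., DMAP, 4 Å molecular sieves, O2, MeCN, 60 °C) forms the C–O bond with retention of the E geometry and gives 21.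

**Further compounds**

F1 | step 4 | 3-ethynyl-4-[(1R,3R)-1-(tert-butyldimethylsilyloxy)-3,7-dimethyloct-6-en-1-yl]furan-2(5H)-one | O=C1OCC(=C1C#C)[C@H](O[Si](C)(C)C(C)(C)C)C[C@H](C)CCC=C(C)C
F2 | step 4 | 4-[(1R,3R)-1-(tert-butyldimethylsilyloxy)-3,7-dimethyloct-6-en-1-yl]-3-[1-(4-methylbenzenesulfonyl)-1H-1,2,3-triazol-4-yl]furan-2(5H)-one | O=C1OCC(=C1c1cn(nn1)S(=O)(=O)c1ccc(C)cc1)[C@H](O[Si](C)(C)C(C)(C)C)C[C@H](C)CCC=C(C)C
F3 | step 4 | N-{[(4R,6S,7R)-4-(tert-butyldimethylsilyloxy)-6-methyl-6-(4-methylpent-3-en-1-yl)-1-oxo-1,3,4,5,6,7-hexahydroisobenzofuran-7-yl]methylidene}-4-methylbenzenesulfonamide | O=C1OCC2=C1[C@H](C=NS(=O)(=O)c1ccc(C)cc1)[C@@](C)(CCC=C(C)C)C[C@H]2O[Si](C)(C)C(C)(C)C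
F4 | step 4 | (4R,6S,7R)-4-(tert-butyldimethylsilyloxy)-6-methyl-6-(4-methylpent-3-en-1-yl)-1-oxo-1,3,4,5,6,7-hexahydroisobenzofuran-7-carbaldehyde | O=C1OCC2=C1[C@H](C=O)[C@@](C)(CCC=C(C)C)C[C@H]2O[Si](C)(C)C(C)(C)C
F5 | step 4 | (4R,6S,7R)-4-(tert-butyldimethylsilyloxy)-6-methyl-6-(4-methylpent-3-en-1-yl)-1-oxo-1,3,4,5,6,7-hexahydroisobenzofuran-7-carboxylic acid | O=C1OCC2=C1[C@H](C(=O)O)[C@@](C)(CCC=C(C)C)C[C@H]2O[Si](C)(C)C(C)(C)C
F6 | step 3 | ethyl 2-{4-[(1R,3R)-1-(tert-butyldimethylsilyloxy)-3,7-dimethyloct-6-en-1-yl]-2-oxo-2,5-dihydrofuran-3-yl}acetate | O=C1OCC(=C1CC(=O)OCC)[C@H](O[Si](C)(C)C(C)(C)C)C[C@H](C)CCC=C(C)C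
F7 | step 11 | 1-{(1S,4R,6S,7R)-4-(tert-butyldimethylsilyloxy)-6-methyl-6-(4-methylpent-3-en-1-yl)-7-[(E)-2-(4,4,5,5-tetramethyl-1,3,2-dioxaborolan-2-yl)ethenyl]-1,3,4,5,6,7-hexahydroisobenzofuran-1-yl}propan-2-one | CC(=O)C[C@@H]1OCC2=C1[C@H](/C=C/B1OC(C)(C)C(C)(C)O1)[C@@](C)(CCC=C(C)C)C[C@H]2O[Si](C)(C)C(C)(C)C
F8 | step 11 | potassium {(E)-2-[(1S,4R,6S,7R)-4-(tert-butyldimethylsilyloxy)-6-methyl-6-(4-methylpent-3-en-1-yl)-1-(2-oxopropyl)-1,3,4,5,6,7-hexahydroisobenzofuran-7-yl]ethenyl}trifluoroborate | CC(=O)C[C@@H]1OCC2=C1[C@H](/C=C/[B-](F)(F)F)[C@@](C)(CCC=C(C)C)C[C@H]2O[Si](C)(C)C(C)(C)C.[K+]
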